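**Retrosynthetic overview**

- Target ⇒ macrocyclic β-hydroxy ketone + cinnamaldehyde: the C6–O acyl bond (and the C8–H bond) is made last by a samarium-catalysed Tishchenko acyl transfer, the key step.
- Macrocyclic aldol ⇒ acyclic α-chloro keto epoxy-aldehyde: the ten-membered carbocycle is closed at C6–C7 by an intramolecular samarium Reformatsky aldol.
- Epoxy-aldehyde ⇒ Z-allylic alcohol: the oxirane C–O bonds come from a Sharpless asymmetric epoxidation, which sets the absolute configuration; a double oxidation follows.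
- Chlorohydrin chain ⇒ nerol-derived allylic chloride + 2-chloro-3-methylbutanal: C8–C9 by alpha-selective allylbarium addition.
- Ring order: oxirane first (step 6), cyclodecene second (step 8).

Assumption: the SMILES is taken literally, i.e. a 1(10)E olefin and an oxirane on which C3 and C6 are cis (4S,5R,6S,7R,8R). Germacrane numbers are used in the comments: C1=C10 (methyl on C10), C4–C5 oxirane (methyl on C4), C6 ester, C7 isopropyl, C8 hydroxyl.

**Step 1**
Reactants: 1 nerol, (2Z)-3,7-dimethylocta-2,6-dien-1-ol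
Product: 2 2-{[(2Z)-3,7-dimethylocta-2,6-dien-1-yl]oxy}oxane
Conditions: DHP (1.3 equiv), PPTS (5 mol%), CH2Cl2, rt
Reagents that add atoms: 3,4-dihydro-2H-pyran, C1=COCCC1
Why: Acid-catalysed tetrahydropyranylation (acetal formation) masks the allylic hydroxyl for the oxidation and organobarium steps; the acetal carbon is racemic and is removed in step 5.

**Step 2**
Reactants: 2 2-{[(2Z)-3,7-dimethylocta-2,6-dien-1-yl]oxy}oxane
Product: 3 (2E,6Z)-2,6-dimethyl-8-(oxan-2-yloxy)octa-2,6-dien-1-ol
Conditions: SeO2 (0.3 equiv), t-BuOOH (3 equiv), salicylic acid (10 mol%), CH2Cl2, 0 °C to rt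
Reagents that add atoms: SeO2, O=[Se]=O; tert-butyl hydroperoxide, CC(C)(C)OO
Why: Sharpless–Umbreit allylic oxidation (ene reaction, then 2,3-sigmatropic shift) hydroxylates only the E-methyl group of the terminal trisubstituted olefin, giving the E allylic alcohol whose carbon becomes C9; the oxygen-bearing olefin is deactivated.

**Step 3**
Reactants: 3 (2E,6Z)-2,6-dimethyl-8-(oxan-2-yloxy)octa-2,6-dien-1-ol
Product: 4 2-{[(2Z,6E)-8-chloro-3,7-dimethylocta-2,6-dien-1-yl]oxy}oxane
Conditions: NCS (1.2 equiv), Me2S (1.3 equiv), CH2Cl2, −20 to 0 °C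
Reagents that add atoms: N-chlorosuccinimide, O=C1CCC(=O)N1Cl
Why: Corey–Kim chlorination converts the primary allylic alcohol into the chloride by SN2 on the alkoxysulfonium salt, without allylic transposition or loss of olefin geometry and without touching the acetal.

**Step 4**
Reactants: 5 3-methylbutanal
Product: 6 2-chloro-3-methylbutanal (racemic)
Conditions: NCS (1.05 equiv), DL-proline (10 mol%), CH2Cl2, 0 °C to rt; used as a distilled solution
Reagents that add atoms: N-chlorosuccinimide, O=C1CCC(=O)N1Cl
Why: Enamine-catalysed α-chlorination of an aldehyde installs the halogen that later allows regiospecific enolate formation at C7; racemic material suffices because this centre becomes sp2 in step 8.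

**Step 5**
Reactants: 4 2-{[(2Z,6E)-8-chloro-3,7-dimethylocta-2,6-dien-1-yl]oxy}oxane; 6 2-chloro-3-methylbutanal
Product: 9 (2Z,6E)-10-chloro-3,7,11-trimethyldodeca-2,6-diene-1,9-diol (diastereomer mixture), via allylbarium chloride 7 (not isolated), via THP-protected chlorohydrin 8 (not isolated)
Conditions: BaI2 (1.1 equiv), lithium biphenylide (2.2 equiv), THF, rt; then 4, −78 °C; then 6 (1.2 equiv), −78 °C; aq. NH4Cl; then PPTS (20 mol%), MeOH, 40 °C
Reagents that add atoms: none
Why: Yamamoto-type allylbarium carbonyl addition occurs at the unsubstituted (alpha) allyl terminus with retention of the E olefin and forms C8–C9 as a linear homoallylic chlorohydrin, and acid methanolysis then removes the THP group; the two new centres (C7, C8) form as a mixture and are both erased later.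

**Step 6**
Reactants: 9 (2Z,6E)-10-chloro-3,7,11-trimethyldodeca-2,6-diene-1,9-diol
Product: 10 (2R,3S,6E)-10-chloro-2,3-epoxy-3,7,11-trimethyldodec-6-ene-1,9-diol
Conditions: Ti(OiPr)4 (10 mol%), D-(−)-diethyl tartrate (12 mol%), t-BuOOH (2 equiv), 4 Å MS, CH2Cl2, −20 °C
Reagents that add atoms: tert-butyl hydroperoxide, CC(C)(C)OO
Why: Catalytic Sharpless asymmetric epoxidation of the Z-trisubstituted primary allylic alcohol, in which D-(−)-tartrate directs oxygen to the face that gives the (2R,3S)-oxirane (C5 R and C4 S of the target) and syn transfer to the Z olefin places C3 and C6 cis on the oxirane; the non-allylic secondary alcohol and the remote olefin do not react.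

**Step 7**
Reactants: 10 (2R,3S,6E)-10-chloro-2,3-epoxy-3,7,11-trimethyldodec-6-ene-1,9-diol
Product: 11 (2S,3S)-3-[(3E)-7-chloro-4,8-dimethyl-6-oxonon-3-en-1-yl]-3-methyloxirane-2-carbaldehyde (C7 epimer mixture)
Conditions: DMP (3 equiv), pyridine (6 equiv), CH2Cl2, 0 °C to rt
Reagents that add atoms: none
Why: Dess–Martin oxidation converts the primary epoxy alcohol into the epoxy aldehyde and the chlorohydrin into the α-chloro ketone in one buffered operation that leaves the oxirane centres untouched; the carbinol centre at C8 is erased and both C7 epimers give the same enolate.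

**Step 8**
Reactants: 11 (2S,3S)-3-[(3E)-7-chloro-4,8-dimethyl-6-oxonon-3-en-1-yl]-3-methyloxirane-2-carbaldehyde
Product: 13 (1R,2S,3S,6E,10S)-2-hydroxy-6,10-dimethyl-3-(propan-2-yl)-11-oxabicyclo[8.1.0]undec-6-en-4-one, via samarium enolate 12 (not isolated)
Conditions: SmI2 (2.2 equiv, 0.1 M in THF, added over 4 h), THF, 0.003 M, −78 °C; pH 7 buffer
Reagents that add atoms: none
Why: Samarium Reformatsky-type aldol in which SmI2 cleaves the C–Cl bond to give a trivalent samarium (Z)-enolate regiospecifically at C7 (no enolisation toward the doubly activated C9), and this enolate closes the ten-membered ring on the aldehyde through a chair Zimmerman–Traxler transition state with samarium also bound to the oxirane oxygen, which should give the 6,7-syn and 5,6-syn (chelation-controlled) aldol, i.e. C6 (S) and C7 in the target's spatial arrangement.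

**Step 9**
Reactants: 13 (1R,2S,3S,6E,10S)-2-hydroxy-6,10-dimethyl-3-(propan-2-yl)-11-oxabicyclo[8.1.0]undec-6-en-4-one; 14 (2E)-3-phenylprop-2-enal (cinnamaldehyde)
Product: 16 (1R,2S,3R,4R,6E,10S)-4-hydroxy-6,10-dimethyl-3-(propan-2-yl)-11-oxabicyclo[8.1.0]undec-6-en-2-yl (2E)-3-phenylprop-2-enoate, via samarium hemiacetal alkoxide 15 (not isolated)
Conditions: SmI2 (30 mol%) pre-mixed with 14 (6 equiv), THF, −10 °C; then 13, −10 °C, 2 h
Reagents that add atoms: none
Why: Proposed new method: an Evans–Tishchenko acyl-transfer reduction run with an α,β-unsaturated aldehyde on a strained medium-ring aldol that carries a neighbouring oxirane, in which the C6 alkoxide adds to cinnamaldehyde to form the C6–O–C hemiacetal bond (15), trivalent samarium bridges the hemiacetal oxygen and the C8 carbonyl, and the hemiacetal hydrogen is delivered intramolecularly through a six-membered chair so that C8 becomes R (1,3-anti to the C6 oxygen) while the hemiacetal collapses to the cinnamate on O6 only; the enal serves purely as hydride donor (its C=C is untouched and the conjugated ester product makes the transfer more favourable), and the catalyst is pre-formed by letting SmI2 reduce a little cinnamaldehyde so that no divalent samarium meets the oxirane; the closest known reaction is the SmI2-catalysed Evans–Tishchenko reduction of acyclic β-hydroxy ketones with saturated or aromatic aldehydes.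

**Compound list**

1 | nerol, (2Z)-3,7-dimethylocta-2,6-dien-1-ol | CC(C)=CCC/C(C)=C\CO | starting material
2 | 2-{[(2Z)-3,7-dimethylocta-2,6-dien-1-yl]oxy}oxane (racemic at the acetal carbon) | CC(C)=CCC/C(C)=C\COC1CCCCO1 | intermediate
3 | (2E,6Z)-2,6-dimethyl-8-(oxan-2-yloxy)octa-2,6-dien-1-ol | OC/C(C)=C/CC/C(C)=C\COC1CCCCO1 | intermediate
4 | 2-{[(2Z,6E)-8-chloro-3,7-dimethylocta-2,6-dien-1-yl]oxy}oxane | ClC/C(C)=C/CC/C(C)=C\COC1CCCCO1 | intermediate
5 | 3-methylbutanal | CC(C)CC=O | starting material
6 | 2-chloro-3-methylbutanal (racemic) | CC(C)C(Cl)C=O | intermediate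
7 | [(2E,6Z)-2,6-dimethyl-8-(oxan-2-yloxy)octa-2,6-dien-1-yl]barium chloride | Cl[Ba]C/C(C)=C/CC/C(C)=C\COC1CCCCO1 | intermediate
8 | (6E,10Z)-3-chloro-2,6,10-trimethyl-12-(oxan-2-yloxy)dodeca-6,10-dien-4-ol (diastereomer mixture) | CC(C)C(Cl)C(O)C/C(C)=C/CC/C(C)=C\COC1CCCCO1 | intermediate
9 | (2Z,6E)-10-chloro-3,7,11-trimethyldodeca-2,6-diene-1,9-diol (mixture at C9 and C10) | CC(C)C(Cl)C(O)C/C(C)=C/CC/C(C)=C\CO | intermediate
10 | (2R,3S,6E)-10-chloro-2,3-epoxy-3,7,11-trimethyldodec-6-ene-1,9-diol (mixture at C9 and C10) | CC(C)C(Cl)C(O)C/C(C)=C/CC[C@]1(C)O[C@@H]1CO | intermediate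
11 | (2S,3S)-3-[(3E)-7-chloro-4,8-dimethyl-6-oxonon-3-en-1-yl]-3-methyloxirane-2-carbaldehyde (same oxirane geometry as 10; descriptor at C2 changes because of the aldehyde) | CC(C)C(Cl)C(=O)C/C(C)=C/CC[C@]1(C)O[C@@H]1C=O | intermediate
12 | diiodosamarium (Z)-enolate of 11 (trivalent samarium on the C8 oxygen, C7=C8, oxygen cis to isopropyl) | CC(C)/C=C(\O[Sm](I)I)C/C(C)=C/CC[C@]1(C)O[C@@H]1C=O | intermediate
13 | (1R,2S,3S,6E,10S)-2-hydroxy-6,10-dimethyl-3-(propan-2-yl)-11-oxabicyclo[8.1.0]undec-6-en-4-one (germacrane: 4S,5R,6S with the isopropyl carbon arranged as in the target; its descriptor reads S here because C8 is a carbonyl) | C/C1=C\CC[C@]2(C)O[C@@H]2[C@@H](O)[C@H](C(C)C)C(=O)C1 | intermediate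
14 | (2E)-3-phenylprop-2-enal (cinnamaldehyde) | O=C/C=C/c1ccccc1 | starting material
15 | diiodosamarium hemiacetal alkoxide formed from the C6 hydroxyl of 13 and 14 | C/C1=C\CC[C@]2(C)O[C@@H]2[C@@H](OC(O[Sm](I)I)/C=C/c2ccccc2)[C@H](C(C)C)C(=O)C1 | intermediate
16 | (1R,2S,3R,4R,6E,10S)-4-hydroxy-6,10-dimethyl-3-(propan-2-yl)-11-oxabicyclo[8.1.0]undec-6-en-2-yl (2E)-3-phenylprop-2-enoate (germacrane: 4S,5R,6S,7R,8R) | C/C1=C\CC[C@]2(C)O[C@@H]2[C@@H](OC(=O)/C=C/c2ccccc2)[C@H](C(C)C)[C@H](O)C1 | target

**Step count and risks**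

Total steps: 9. Longest linear sequence: 8 (steps 1, 2, 3, 5, 6, 7, 8, 9); step 4 is a one-step branch.

Steps most likely to fail:

Step 5 (allylbarium addition). The risks are alpha versus gamma attack, erosion of the E olefin, and the handling of zerovalent barium. The fallback sets out from 4 and comes back at 8. Sodium thiophenolate (DMF, 0 °C) displaces the chloride of 4 to give the allyl phenyl sulfide 2-{[(2Z,6E)-3,7-dimethyl-8-(phenylsulfanyl)octa-2,6-dien-1-yl]oxy}oxane F1. Reductive lithiation with lithium 4,4'-di-tert-butylbiphenylide (THF, −78 °C) gives the allyllithium [(2E,6Z)-2,6-dimethyl-8-(oxan-2-yloxy)octa-2,6-dien-1-yl]lithium F2. CeCl3 converts it to the allylcerium reagent dichloro[(2E,6Z)-2,6-dimethyl-8-(oxan-2-yloxy)octa-2,6-dien-1-yl]cerium F3. Allylcerium reagents add to aldehydes at the less substituted terminus, so addition of 6 gives 8, which is methanolysed to 9 as in step 5.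

Step 8 (ten-membered ring closure). The risks are ring strain, competing reduction of the epoxy aldehyde by SmI2, and the C6/C7 diastereoselectivity, which rests on a transition-state model and is not secured by precedent. The fallback sets out from 11 and comes back at 13. Zn dust, Me3SiCl and TMEDA (Et2O, 0 °C) turn the α-chloro ketone regiospecifically into the silyl enol ether (2S,3S)-3-methyl-3-[(3E,6Z)-4,8-dimethyl-6-(trimethylsilyloxy)nona-3,6-dien-1-yl]oxirane-2-carbaldehyde F4. A fluoride-triggered intramolecular Mukaiyama-type aldol (TASF 1.1 equiv, THF, −78 °C, 0.003 M) then closes the ring without a reducing metal or a Lewis acid; this open-transition-state aldol is syn-selective whatever the enol ether geometry, and gives 13.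

Step 9 (the new acyl-transfer reduction). The risks are oxirane opening by Lewis-acidic samarium iodides, Payne migration of the C6 alkoxide, retro-aldol ring opening, and a low hemiacetal population with an enal. The fallback sets out from 13 and comes back at 16, using known chemistry only. Cinnamoyl chloride (pyridine, DMAP cat., CH2Cl2, −20 °C) acylates the C6 hydroxyl to give the keto ester (1R,2S,3S,6E,10S)-6,10-dimethyl-4-oxo-3-(propan-2-yl)-11-oxabicyclo[8.1.0]undec-6-en-2-yl (2E)-3-phenylprop-2-enoate F5. Reagent-controlled reduction of the C8 ketone with (S)-Me-CBS (20 mol%) and catecholborane (toluene, −78 °C) then gives the 8R alcohol 16.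

**Further compounds**

F1 | step 5 | 2-{[(2Z,6E)-3,7-dimethyl-8-(phenylsulfanyl)octa-2,6-dien-1-yl]oxy}oxane | c1ccccc1SC/C(C)=C/CC/C(C)=C\COC2CCCCO2
F2 | step 5 | [(2E,6Z)-2,6-dimethyl-8-(oxan-2-yloxy)octa-2,6-dien-1-yl]lithium | [Li]C/C(C)=C/CC/C(C)=C\COC1CCCCO1
F3 | step 5 | dichloro[(2E,6Z)-2,6-dimethyl-8-(oxan-2-yloxy)octa-2,6-dien-1-yl]cerium | Cl[Ce](Cl)C/C(C)=C/CC/C(C)=C\COC1CCCCO1
F4 | step 8 | (2S,3S)-3-methyl-3-[(3E,6Z)-4,8-dimethyl-6-(trimethylsilyloxy)nona-3,6-dien-1-yl]oxirane-2-carbaldehyde | CC(C)/C=C(\O[Si](C)(C)C)C/C(C)=C/CC[C@]1(C)O[C@@H]1C=O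
F5 | step 9 | (1R,2S,3S,6E,10S)-6,10-dimethyl-4-oxo-3-(propan-2-yl)-11-oxabicyclo[8.1.0]undec-6-en-2-yl (2E)-3-phenylprop-2-enoate | C/C1=C\CC[C@]2(C)O[C@@H]2[C@@H](OC(=O)/C=C/c2ccccc2)[C@H](C(C)C)C(=O)C1
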